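**Strategy.** The target is a 20-membered diaryl ether in which ring A (one hydroxyl, meta-bridged) and ring B (ether carbon C1 flanked by the hydroxylated C2 and C6, chain at C4) are joined by one oxygen and twelve methylenes. Everything rests on disconnecting the O–C1 bond of ring B. Because C1 sits between two oxygenated carbons, it is the site at which a 1,3-dimethoxyarene is lithiated, so an iodide can be placed exactly there. The precursor is an open 1,12-diaryldodecane carrying a free ring A phenol and a 4-iodo-3,5-dimethoxyphenyl ring B; one CuI-catalysed Ullmann etherification then forms the ether bond and the macrocycle together.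

Key step: step 6

Remark on the chemistry: the target has no stereocentre and its tether counts exactly twelve CH2 groups, so the chain source must be the C12 diene dodeca-1,11-diene (C12H22, eight methylenes between two vinyl groups). The ring A phenol is carried as a triisopropylsilyl ether, which withstands aqueous phosphate and n-BuLi and, through its bulk, does not direct lithiation onto ring A.

Step 1
Reactants: 1 1-bromo-3,5-dimethoxybenzene; 2 dodeca-1,11-diene
Product: 4 1-(dodec-11-en-1-yl)-3,5-dimethoxybenzene, via dodec-11-enyl-9-BBN 3 (not isolated)
Conditions: 2 (4 equiv), 9-BBN (1 equiv), THF, 0 °C to rt; then 1 (0.8 equiv), PdCl2(dppf) (3 mol%), 3 M aq K3PO4, DMF, 60 °C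
Reagents that add atoms: none
Why: Anti-Markovnikov hydroboration of one terminal alkene of the diene, which is kept in excess so that mono-addition should dominate, gives a primary alkylborane that undergoes B-alkyl Suzuki–Miyaura coupling with the aryl bromide, the bidentate dppf ligand disfavouring β-hydride elimination.

Step 2
Reactants: 5 3-bromo-5-methoxyphenol
Product: 6 (3-bromo-5-methoxyphenoxy)triisopropylsilane
Conditions: TIPSCl, imidazole, DMF, rt
Reagents that add atoms: triisopropylsilyl chloride (TIPSCl), CC(C)[Si](Cl)(C(C)C)C(C)C
Why: Imidazole-promoted O-silylation of a phenol is routine, and the bulky triisopropylsilyl ether is chosen because it should survive the basic coupling and the lithiation that follow.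

Step 3
Reactants: 4 1-(dodec-11-en-1-yl)-3,5-dimethoxybenzene; 6 (3-bromo-5-methoxyphenoxy)triisopropylsilane
Product: 8 {3-[12-(3,5-dimethoxyphenyl)dodecyl]-5-methoxyphenoxy}triisopropylsilane, via 12-aryldodecyl-9-BBN 7 (not isolated)
Conditions: 9-BBN (1.3 equiv), THF, 0 °C to rt; then 6, PdCl2(dppf) (3 mol%), 3 M aq K3PO4, THF, 60 °C
Reagents that add atoms: none
Why: A second hydroboration/B-alkyl Suzuki–Miyaura coupling joins the terminal carbon of the chain to ring A at its C–Br bond, while the methyl ethers and the hindered aryl silyl ether should tolerate the mildly basic two-phase medium.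

Step 4
Reactants: 8 {3-[12-(3,5-dimethoxyphenyl)dodecyl]-5-methoxyphenoxy}triisopropylsilane
Product: 10 {3-[12-(4-iodo-3,5-dimethoxyphenyl)dodecyl]-5-methoxyphenoxy}triisopropylsilane, via ring B aryllithium 9 (not isolated)
Conditions: n-BuLi (1.2 equiv), THF, 0 °C, 2 h; then I2 (1.3 equiv), THF, −78 °C to rt
Reagents that add atoms: iodine (I2), [I][I]
Why: Directed ortho-metalation should occur at the ring B C–H between the two methoxy groups, the only doubly activated and doubly coordinated site, much faster than at the singly methoxy-activated ring A positions that the silyloxy group shields, and iodine then traps the aryllithium at that carbon.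

Step 5
Reactants: 10 {3-[12-(4-iodo-3,5-dimethoxyphenyl)dodecyl]-5-methoxyphenoxy}triisopropylsilane
Product: 11 3-[12-(4-iodo-3,5-dimethoxyphenyl)dodecyl]-5-methoxyphenol, that is 1-(3-hydroxy-5-methoxyphenyl)-12-(4-iodo-3,5-dimethoxyphenyl)dodecane
Conditions: TBAF, AcOH (1:1), THF, 0 °C to rt
Reagents that add atoms: none
Why: Fluoride-induced desilylation of an aryl silyl ether, buffered with acetic acid, should release the ring A phenol directly and leave the aryl iodide and the methyl ethers untouched.

Step 6
Reactants: 11 3-[12-(4-iodo-3,5-dimethoxyphenyl)dodecyl]-5-methoxyphenol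
Product: 12 trimethyl ether of the target, the 20-membered macrocycle in which a 5-methoxy-1,3-phenylene (ring A) and a 2,6-dimethoxy-1,4-phenylene (ring B) are bridged by one ether oxygen (on C1 of ring B) and by a (CH2)12 chain (on C4 of ring B)
Conditions: CuI (30 mol%), picolinic acid (60 mol%), K3PO4 (3 equiv), degassed DMSO, 90 °C, syringe-pump addition of 11 (final 2 mM)
Reagents that add atoms: none
Why: K3PO4 converts the ring A phenol into its phenoxide, which binds picolinate-ligated monovalent copper; insertion into the ring B C–I bond should give a trivalent copper aryl phenoxide, and reductive elimination forms the O–C1 bond of ring B and returns monovalent copper. The closest known reaction type is the ligand-accelerated Ullmann diaryl ether synthesis (CuI/picolinic acid in DMSO, a system suited to hindered partners) in its intramolecular, macrocyclising form. The single ring closes end to end, the ring A phenoxide oxygen attacking C1 of ring B across the twelve-methylene tether, to give a 20-membered ring made of three ring A atoms, the oxygen, four ring B atoms and twelve CH2 groups. No stereocentre is created. Site selectivity is built into 11, which has one free OH and one C–I bond, the latter fixed between the two methoxy groups by the lithiation of step 4; these ortho methoxy groups can chelate copper and so offset their bulk, while the nucleophile is an unhindered phenol. The preference for ring closure over oligomerisation is secured by slow addition, which keeps the stationary concentration of 11 very low.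

Step 7
Reactants: 12 trimethyl ether of the target
Product: 14 target CNP0314249.0 (ring A 5-hydroxy; ring B 2,6-dihydroxy; same macrocycle), via tris(dibromoboryl) ether 13 (not isolated)
Conditions: BBr3 (6 equiv), CH2Cl2, −78 °C to rt; then H2O, 0 °C
Reagents that add atoms: none
Why: BBr3 demethylation of aryl methyl ethers proceeds by boron coordination to each methoxy oxygen and SN2 removal of the methyl group by bromide, whereas the diaryl ether offers no alkyl carbon to attack and should stay intact, and hydrolysis of the aryl borates releases the three phenols.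

**Compound list**

1 | 1-bromo-3,5-dimethoxybenzene | COc1cc(Br)cc(OC)c1 | starting material
2 | dodeca-1,11-diene | C=CCCCCCCCCCC=C | starting material
3 | 9-(dodec-11-en-1-yl)-9-borabicyclo[3.3.1]nonane | C=CCCCCCCCCCCB1C2CCCC1CCC2 | intermediate (not isolated)
4 | 1-(dodec-11-en-1-yl)-3,5-dimethoxybenzene | COc1cc(CCCCCCCCCCC=C)cc(OC)c1 | intermediate
5 | 3-bromo-5-methoxyphenol | COc1cc(O)cc(Br)c1 | starting material
6 | (3-bromo-5-methoxyphenoxy)triisopropylsilane | COc1cc(Br)cc(O[Si](C(C)C)(C(C)C)C(C)C)c1 | intermediate
7 | 9-[12-(3,5-dimethoxyphenyl)dodecyl]-9-borabicyclo[3.3.1]nonane | COc1cc(CCCCCCCCCCCCB2C3CCCC2CCC3)cc(OC)c1 | intermediate (not isolated)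
8 | {3-[12-(3,5-dimethoxyphenyl)dodecyl]-5-methoxyphenoxy}triisopropylsilane | COc1cc(CCCCCCCCCCCCc2cc(OC)cc(O[Si](C(C)C)(C(C)C)C(C)C)c2)cc(OC)c1 | intermediate
9 | {2,6-dimethoxy-4-[12-(3-methoxy-5-triisopropylsilyloxyphenyl)dodecyl]phenyl}lithium | [Li]c1c(OC)cc(CCCCCCCCCCCCc2cc(OC)cc(O[Si](C(C)C)(C(C)C)C(C)C)c2)cc1OC | intermediate (not isolated)
10 | {3-[12-(4-iodo-3,5-dimethoxyphenyl)dodecyl]-5-methoxyphenoxy}triisopropylsilane | COc1cc(CCCCCCCCCCCCc2cc(OC)cc(O[Si](C(C)C)(C(C)C)C(C)C)c2)cc(OC)c1I | intermediate
11 | 3-[12-(4-iodo-3,5-dimethoxyphenyl)dodecyl]-5-methoxyphenol | COc1cc(O)cc(CCCCCCCCCCCCc2cc(OC)c(I)c(OC)c2)c1 | intermediate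
12 | trimethyl ether of the target (20-membered diaryl ether macrocycle; ring A 5-methoxy, ring B 2,6-dimethoxy) | COc1cc2cc(c1)Oc1c(OC)cc(cc1OC)CCCCCCCCCCCC2 | intermediate
13 | tris(O-dibromoboryl) derivative of the target | BrB(Br)Oc1cc2cc(c1)Oc1c(OB(Br)Br)cc(cc1OB(Br)Br)CCCCCCCCCCCC2 | intermediate (not isolated)
14 | CNP0314249.0 (20-membered diaryl ether macrocycle; ring A 5-hydroxy, ring B 2,6-dihydroxy, twelve-methylene tether) | Oc1cc2cc(c1)Oc1c(O)cc(cc1O)CCCCCCCCCCCC2 | target

**Step count.** Total steps: 7. Longest linear sequence: 6 steps (steps 1, 3, 4, 5, 6, 7).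

**Steps most likely to fail**

1. Step 6. The crowded, electron-rich ring B may lose iodine reductively before the C–O bond forms, or intermolecular coupling may outrun ring closure. The fallback reverses the polarity of the ether formation; it sets out from 4 and comes back at 12. Lithiation of 4 between the methoxy groups with n-BuLi, borylation with B(OMe)3 and oxidation with alkaline H2O2 should give 4-(dodec-11-en-1-yl)-2,6-dimethoxyphenol F1. Hydroboration of F1 with 9-BBN (one extra equivalent for the O–H) and B-alkyl Suzuki–Miyaura coupling with an excess of 1,3-dibromo-5-methoxybenzene under the conditions of step 3 should give 4-[12-(3-bromo-5-methoxyphenyl)dodecyl]-2,6-dimethoxyphenol F2. Intramolecular Ullmann etherification of F2 under the conditions of step 6 (CuI, picolinic acid, K3PO4, dilute DMSO) then pairs a hindered phenol with an unhindered aryl bromide and closes the same macrocycle 12.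

2. Step 4. Deprotonation may compete on ring A or at a benzylic carbon, or the silyl group may migrate from oxygen to a metalated ring A carbon, so that iodine ends up at the wrong site. The fallback metalates before ring A is present; it sets out from 4 and comes back at 10. Lithiation of 4 (a single arene, hence unambiguous) with n-BuLi in THF and quenching with TMSCl should give [4-(dodec-11-en-1-yl)-2,6-dimethoxyphenyl]trimethylsilane F3. Hydroboration and coupling with 6 as in step 3 should give {3-[12-(3,5-dimethoxy-4-trimethylsilylphenyl)dodecyl]-5-methoxyphenoxy}triisopropylsilane F4, the aryl–silicon bond being inert to the basic coupling. Ipso-iododesilylation of F4 with one equivalent of ICl in CH2Cl2 at −78 °C then replaces silicon by iodine at the same carbon and delivers 10.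

3. Step 1. Hydroboration and coupling may occur at both ends of the symmetric diene, or the surviving double bond may migrate, which would erode the supply of 4. The fallback uses a chain with differentiated ends; it sets out from 1 and comes back at 4. Kumada–Corriu coupling of 1 with dodec-11-en-1-ylmagnesium bromide F5 (prepared from commercial 12-bromododec-1-ene and Mg in THF), catalysed by PdCl2(dppf) in THF, should give 4 directly.

**Further compounds**

F1 | step 6 | 4-(dodec-11-en-1-yl)-2,6-dimethoxyphenol | COc1cc(CCCCCCCCCCC=C)cc(OC)c1O
F2 | step 6 | 4-[12-(3-bromo-5-methoxyphenyl)dodecyl]-2,6-dimethoxyphenol | COc1cc(Br)cc(CCCCCCCCCCCCc2cc(OC)c(O)c(OC)c2)c1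
F3 | step 4 | [4-(dodec-11-en-1-yl)-2,6-dimethoxyphenyl]trimethylsilane | COc1cc(CCCCCCCCCCC=C)cc(OC)c1[Si](C)(C)C
F4 | step 4 | {3-[12-(3,5-dimethoxy-4-trimethylsilylphenyl)dodecyl]-5-methoxyphenoxy}triisopropylsilane | COc1cc(CCCCCCCCCCCCc2cc(OC)cc(O[Si](C(C)C)(C(C)C)C(C)C)c2)cc(OC)c1[Si](C)(C)C
F5 | step 1 | dodec-11-en-1-ylmagnesium bromide | C=CCCCCCCCCCC[Mg]Br
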